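**Retrosynthetic overview**

1. Numbering used here: C1 lactone C=O; C2=C3(OH) enol; C4(Me), C5, C6(Me); C7 ketone; C8, C9, C10; C11(OH); C12(Me)–O(ether); C13(Me)(OH); C14; C15 (carbon bearing the lactone O); C16 (bonded to C2, C8, C15 and the ether O).
2. Enabling feature: the ether oxygen sits on C16, the β-carbon of the enolised 2-acyl-butanolide C3(OH)=C2–C1(=O)–O–C15. The ring O–C16–C15–C10–C11–C12 is therefore the oxa-Michael adduct of 12-OH to an alkylidene acetoacetate C2=C16, and C12–O and C15–C16 are 1,4-cis on the cyclohexane, so only this hydroxyl can reach C16.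
3. The alkylidene C2=C16 is the Knoevenagel product of ketone C16 with the acetoacetate-type ester of the neighbouring tertiary 15-OH. Run inside an 11-membered β-keto lactone (O15–C1 by acylketene capture, C7–C8 by aldol), this one condensation closes the butenolide and cuts out the cyclooctane.
4. Fragments: hydrindanone ketol 20 and aldehyde 5 (from meso-2,4-dimethylglutaric anhydride). The hydrindanone comes from a catalytic asymmetric Diels–Alder reaction of cyclopentenone with a 2-silyloxy-3-methylbutadiene; 13-OH, 11-OH, 12-Me and 15-OH are then all delivered to the convex β-face.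
5. Ring order: cyclohexene and cyclopentanone (Diels–Alder), then transient macrolactone, then butenolide and cyclooctane (one bond), then the oxane, last.

Key step: step 18

Remark: in the names of 9–25 the hydrindane is numbered as an indane (C1 = C16, C2 = C8, C3 = C9, C3a = C10, C4 = C11, C5 = C12, C6 = C13, C7 = C14, C7a = C15) and β is the face of H-3a; C7 in 22–30 is an unassigned mixture of carbinol epimers (SMILES leave it open) that converge in step 19.

**Route**

Step 1
Reactants: 1 meso-2,4-dimethylglutaric anhydride [(3R,5S)-3,5-dimethyloxane-2,6-dione]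
Product: 2 (2R,4S)-2,4-dimethyl-5-oxo-5-(prop-2-en-1-yloxy)pentanoic acid
Conditions: allyl alcohol, quinidine (1.1 equiv), PhMe, −55 °C (quinine if the sense of opening is the opposite)
Reagents that add atoms: allyl alcohol, C=CCO
Why: Alkaloid-mediated desymmetrising alcoholysis of a meso anhydride; choosing which enantiotopic carbonyl becomes the ester fixes the two methyl centres (later C6 and C4) without creating a new stereocentre.

Step 2
Reactants: 2
Product: 4 allyl (2S,4R)-5-hydroxy-2,4-dimethylpentanoate, via mixed carbonic anhydride 3 (not isolated)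
Conditions: i-BuOCOCl, N-methylmorpholine, THF, −15 °C; then NaBH4, MeOH, −15 → 0 °C
Reagents that add atoms: none
Why: Chemoselective reduction of the acid through its mixed anhydride; the allyl ester, the alkene and both stereocentres are untouched.

Step 3
Reactants: 4
Product: 5 allyl (2S,4R)-2,4-dimethyl-5-oxopentanoate
Conditions: Dess–Martin periodinane, NaHCO3, CH2Cl2, 0 °C; used crude
Reagents that add atoms: none
Why: Dess–Martin oxidation under buffered neutral conditions, which should not epimerise the α-methyl aldehyde.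

Step 4
Reactants: 6 3-methylbut-3-en-2-one
Product: 7 triisopropyl[(3-methylbuta-1,3-dien-2-yl)oxy]silane
Conditions: TIPSOTf, Et3N, Et2O, 0 °C
Reagents that add atoms: triisopropylsilyl triflate, CC(C)[Si](C(C)C)(C(C)C)OS(=O)(=O)C(F)(F)F
Why: Soft enolisation and O-silylation of the methyl ketone (silyl enol ether formation) gives the 2-silyloxydiene.

Step 5
Reactants: 7 triisopropyl[(3-methylbuta-1,3-dien-2-yl)oxy]silane; 8 cyclopent-2-en-1-one
Product: 9 (3aS,7aR)-6-methyl-5-(triisopropylsilyloxy)-2,3,3a,4,7,7a-hexahydro-1H-inden-1-one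
Conditions: (R)-B-o-tolyl-diphenylprolinol oxazaborolidine·Tf2NH (20 mol%), CH2Cl2, −78 → −40 °C (enantiomeric catalyst if the facial sense is the opposite)
Reagents that add atoms: none
Why: Chiral oxazaborolidinium-catalysed Diels–Alder reaction of a cycloalkenone with a 2-silyloxydiene: the CH2 next to C–OSi is the nucleophilic terminus and bonds to the enone β-carbon ("para" adduct), suprafacial addition gives the cis ring fusion (C10, C15), and the catalyst shields one face of the coordinated enone, which sets the absolute configuration.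

Step 6
Reactants: 9
Product: 11 (3aS,6R,7aR)-6-hydroxy-6-methylhexahydro-1H-indene-1,5(4H)-dione, via silyloxy epoxide 10 (not isolated)
Conditions: DMDO, acetone, −40 °C; then TBAF, AcOH, THF, 0 °C
Reagents that add atoms: dimethyldioxirane, CC1(C)OO1
Why: Rubottom oxidation: the enol ether is epoxidised on the convex β-face (the α-face is covered by the cis-fused cyclopentanone) and buffered fluoride opens the silyloxy epoxide to the tertiary α-hydroxy ketone, which sets C13 (OH β, Me α).

Step 7
Reactants: 11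
Product: 12 6β-hydroxy-6α-methyl-cis-hexahydrospiro[indene-1,2'-[1,3]dioxolan]-5(4H)-one
Conditions: 1,2-bis(trimethylsilyloxy)ethane, TMSOTf (5 mol%), CH2Cl2, −78 °C
Reagents that add atoms: 1,2-bis(trimethylsilyloxy)ethane, C[Si](C)(C)OCCO[Si](C)(C)C
Why: Aprotic ketalisation with the bis-silyl glycol: the unhindered cyclopentanone should react while the cyclohexanone next to the quaternary carbinol does not, and the low temperature avoids epimerisation at C15.

Step 8
Reactants: 12
Product: 14 4β,6β-dihydroxy-6α-methyl-cis-hexahydrospiro[indene-1,2'-[1,3]dioxolan]-5(4H)-one, via dipotassium alkoxide enolate 13 (not isolated)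
Conditions: KHMDS (2.2 equiv), THF, −78 °C; then 2-(phenylsulfonyl)-3-phenyloxaziridine, −78 °C
Reagents that add atoms: 2-(phenylsulfonyl)-3-phenyloxaziridine, O=S(=O)(c1ccccc1)N1OC1c1ccccc1
Why: Enolate hydroxylation with an N-sulfonyloxaziridine: the ketone can enolise only toward C4 (C6 is quaternary) and the oxidant attacks anti to the C3–C3a bond, on the β-face, which sets C11 (OH β).

Step 9
Reactants: 14
Product: 15 4β-benzyloxy-6β-hydroxy-6α-methyl-cis-hexahydrospiro[indene-1,2'-[1,3]dioxolan]-5(4H)-one
Conditions: 2-benzyloxy-1-methylpyridinium triflate, MgO, PhCF3, 83 °C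
Reagents that add atoms: 2-benzyloxy-1-methylpyridinium triflate, C[n+]1ccccc1OCc1ccccc1.[O-]S(=O)(=O)C(F)(F)F
Why: Neutral thermal benzyl transfer to the secondary hydroxyl (O-benzylation); the tertiary 6-OH is slower, and neutral conditions avoid α-ketol rearrangement and C4 epimerisation.

Step 10
Reactants: 15
Product: 16 4β-benzyloxy-5β,6α-dimethyl-cis-octahydrospiro[indene-1,2'-[1,3]dioxolane]-5α,6β-diol
Conditions: MeMgBr (3 equiv), THF, −78 → 0 °C
Reagents that add atoms: methylmagnesium bromide, C[Mg]Br
Why: Grignard addition to the α-alkoxy ketone: the equatorial approach is blocked by the two flanking oxygen substituents and the α-face by the ring-fusion bond, so methyl should enter on the convex β-face, which sets C12 (Me β, OH α).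

Step 11
Reactants: 16
Product: 17 4β-benzyloxy-5α,6β-dihydroxy-5β,6α-dimethyl-cis-octahydro-1H-inden-1-one
Conditions: PPTS, acetone–H2O (9:1), 50 °C
Reagents that add atoms: water, O
Why: Acid-catalysed acetal hydrolysis; PPTS is too weak to start a pinacol shift of the ditertiary diol, and epimerisation at C7a does not matter because C7a is planarised in step 12.

Step 12
Reactants: 17
Product: 18 4β-benzyloxy-5β,6α-dimethyl-1,5α,6β-tris(trimethylsilyloxy)-3,3a,4,5,6,7-hexahydro-2H-indene
Conditions: TMSOTf (4 equiv), Et3N, CH2Cl2, 0 → 23 °C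
Reagents that add atoms: trimethylsilyl triflate, C[Si](C)(C)OS(=O)(=O)C(F)(F)F
Why: Silylation of both tertiary alcohols and enol silylation under equilibrating conditions, which should favour the more substituted ring-fusion silyl enol ether.

Step 13
Reactants: 18
Product: 20 4β-benzyloxy-7aβ-hydroxy-5β,6α-dimethyl-5α,6β-bis(trimethylsilyloxy)-cis-octahydro-1H-inden-1-one, via lithium enolate 19 (not isolated)
Conditions: MeLi, THF, 0 °C; then 2-(phenylsulfonyl)-3-phenyloxaziridine, −78 °C
Reagents that add atoms: 2-(phenylsulfonyl)-3-phenyloxaziridine, O=S(=O)(c1ccccc1)N1OC1c1ccccc1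
Why: Regiospecific lithium enolate from the silyl enol ether followed by oxaziridine hydroxylation; attack syn to H-3a gives the cis-fused ketol, the low-strain fusion, which sets C15 (OH β).

Step 14
Reactants: 20 (ketol); 5 allyl (2S,4R)-2,4-dimethyl-5-oxopentanoate
Product: 22 2β-(5-allyloxy-1-hydroxy-2,4-dimethyl-5-oxopentyl) derivative of 20 (C6 R and C4 S; C7 epimers), via dilithium alkoxide enolate 21 (not isolated)
Conditions: LDA (2.2 equiv), THF, −78 °C; then 5, −78 °C
Reagents that add atoms: none
Why: Lithium aldol addition: C8 is the only enolisable position, and the aldehyde approaches on the convex face that also carries the lithium alkoxide at O15, so the C7–C8 bond forms cis to O15 (sets C8).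

Step 15
Reactants: 22
Product: 23 7-O-triethylsilyl ether of 22
Conditions: TESCl, imidazole, DMF, 0 °C
Reagents that add atoms: chlorotriethylsilane, CC[Si](Cl)(CC)CC
Why: Silyl ether formation at the secondary carbinol only (the tertiary α-ketol hydroxyl does not react under these conditions); it blocks retro-aldol cleavage and ketene capture by 7-OH.

Step 16
Reactants: 23
Product: 24 carboxylic acid from 23 (allyl ester cleaved)
Conditions: Pd(PPh3)4 (5 mol%), morpholine, THF, 23 °C
Reagents that add atoms: none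
Why: Tsuji–Trost deallylation through the π-allylpalladium complex, neutral toward silyl ethers, the benzyl ether and the β-silyloxy ketone.

Step 17
Reactants: 24
Product: 25 acyl Meldrum's acid from 24 (5-acyl-2,2-dimethyl-1,3-dioxane-4,6-dione)
Conditions: Meldrum's acid, EDC·HCl, DMAP, CH2Cl2, 0 → 23 °C
Reagents that add atoms: Meldrum's acid (2,2-dimethyl-1,3-dioxane-4,6-dione), CC1(C)OC(=O)CC(=O)O1
Why: Carbodiimide-mediated C-acylation of Meldrum's acid, the standard acylketene precursor; it brings in C1 and C2.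

Step 18
Reactants: 25
Product: 30 11-O-benzyl-7-deoxo-7-hydroxy derivative of the target (C7 epimers), via acylketene 26 (not isolated), via macrolactone 27 (not isolated), via silylated alkylidene butenolide 28 (not isolated), via desilylated alkylidene butenolide 29 (not isolated)
Conditions: PhMe (0.5 mM, slow addition), 110 °C; then Et3N (5 equiv), 23 °C; then TBAF (5 equiv), THF, 0 → 23 °C (one pot)
Reagents that add atoms: none
Why: Heating the acyl Meldrum's acid gives acylketene 26 by retro-[4+2] loss of acetone and CO2, and at high dilution the only free hydroxyl (15-OH) captures it to give the 11-membered β-keto lactone 27 (acylketene macrolactonisation, an established entry to medium and large β-keto lactones). Et3N then brings about the intramolecular Knoevenagel condensation of C2 with the C16 ketone (the classical butenolide synthesis from acetoacetates of α-ketols), and fluoride frees 12-OH, which adds to C16 of alkylidene acetoacetate 29 (intramolecular oxa-Michael addition). Modes of closure: macrolactone by O-acylation; butenolide by 5-(enolexo)-exo-trig aldol addition and E1cB dehydration, the new C2–C16 bond at the same time dividing the macrocycle into lactone and cyclooctane; oxane by 6-exo-trig conjugate addition on a boat cyclohexane, which completes the 2-oxabicyclo[2.2.2]octane. The one new stereocentre, C16, is set by the tether: its three carbon ligands are held by the rings and oxygen can arrive only from the face on which C12–O lies (C12–O and C15–C16 are 1,4-cis from steps 5 and 10), while C8 stays cis because it is part of the cyclooctane. The selectivities needed are ketene capture by 15-OH only (all other hydroxyls are silylated or benzylated), condensation of C2 with C16 and not C7 (C7 is kept as a silyl ether) and etherification by 12-OH only (13-OH is 1,3-trans to C16 and cannot bridge, 11-O is benzylated, 7-OH could only give an oxetane). The ether closure is the sink of the sequence because it exchanges the strained tetrasubstituted alkene at the ring fusion for the stabilised enolate of the β-keto lactone.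

Step 19
Reactants: 30
Product: 31 11-O-benzyl ether of the target
Conditions: Dess–Martin periodinane, NaHCO3, CH2Cl2, 0 °C
Reagents that add atoms: none
Why: Dess–Martin oxidation of the only secondary alcohol (11-O is benzylated, 13-OH is tertiary); both C7 epimers converge on the ketone.

Step 20
Reactants: 31
Product: 32 target CNP0073203.1
Conditions: H2 (1 atm), Pd(OH)2/C, EtOAc, 23 °C
Reagents that add atoms: none
Why: Hydrogenolysis of the benzyl ether; the tetrasubstituted enol double bond and the ketone should not be reduced under these conditions.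

**Compound list**

1 | meso-2,4-dimethylglutaric anhydride, (3R,5S)-3,5-dimethyloxane-2,6-dione | O=C1[C@H](C)C[C@H](C)C(=O)O1 | starting material
2 | (2R,4S)-2,4-dimethyl-5-oxo-5-(prop-2-en-1-yloxy)pentanoic acid | OC(=O)[C@H](C)C[C@H](C)C(=O)OCC=C | intermediate
3 | mixed isobutyl carbonic anhydride of 2 (not isolated) | CC(C)COC(=O)OC(=O)[C@H](C)C[C@H](C)C(=O)OCC=C | intermediate
4 | allyl (2S,4R)-5-hydroxy-2,4-dimethylpentanoate | OC[C@H](C)C[C@H](C)C(=O)OCC=C | intermediate
5 | allyl (2S,4R)-2,4-dimethyl-5-oxopentanoate | O=C[C@H](C)C[C@H](C)C(=O)OCC=C | intermediate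
6 | 3-methylbut-3-en-2-one | CC(=O)C(C)=C | starting material
7 | triisopropyl[(3-methylbuta-1,3-dien-2-yl)oxy]silane | C=C(C)C(=C)O[Si](C(C)C)(C(C)C)C(C)C | intermediate
8 | cyclopent-2-en-1-one | O=C1C=CCC1 | starting material
9 | (3aS,7aR)-6-methyl-5-(triisopropylsilyloxy)-2,3,3a,4,7,7a-hexahydro-1H-inden-1-one | O=C1CC[C@H]2CC(O[Si](C(C)C)(C(C)C)C(C)C)=C(C)C[C@@H]12 | intermediate
10 | 5β,6β-epoxide of 9 (silyloxy epoxide, not isolated) | O=C1CC[C@H]2C[C@]3(O[Si](C(C)C)(C(C)C)C(C)C)O[C@]3(C)C[C@@H]12 | intermediate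
11 | (3aS,6R,7aR)-6-hydroxy-6-methylhexahydro-1H-indene-1,5(4H)-dione | O=C1CC[C@H]2CC(=O)[C@](C)(O)C[C@@H]12 | intermediate
12 | 6β-hydroxy-6α-methyl-cis-hexahydrospiro[indene-1,2'-[1,3]dioxolan]-5(4H)-one | C12(OCCO1)CC[C@H]3CC(=O)[C@](C)(O)C[C@@H]23 | intermediate
13 | dipotassium 6-alkoxide 4-en-5-olate of 12 (not isolated) | C12(OCCO1)CC[C@H]3C=C(O[K])[C@](C)(O[K])C[C@@H]23 | intermediate
14 | 4β,6β-dihydroxy-6α-methyl-cis-hexahydrospiro[indene-1,2'-[1,3]dioxolan]-5(4H)-one | C12(OCCO1)CC[C@H]3[C@H](O)C(=O)[C@](C)(O)C[C@@H]23 | intermediate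
15 | 4β-benzyloxy-6β-hydroxy-6α-methyl-cis-hexahydrospiro[indene-1,2'-[1,3]dioxolan]-5(4H)-one | C12(OCCO1)CC[C@H]3[C@H](OCc4ccccc4)C(=O)[C@](C)(O)C[C@@H]23 | intermediate
16 | 4β-benzyloxy-5β,6α-dimethyl-cis-octahydrospiro[indene-1,2'-[1,3]dioxolane]-5α,6β-diol | C12(OCCO1)CC[C@H]3[C@H](OCc4ccccc4)[C@@](C)(O)[C@](C)(O)C[C@@H]23 | intermediate
17 | 4β-benzyloxy-5α,6β-dihydroxy-5β,6α-dimethyl-cis-octahydro-1H-inden-1-one | O=C1CC[C@H]2[C@H](OCc3ccccc3)[C@@](C)(O)[C@](C)(O)C[C@@H]12 | intermediate
18 | 4β-benzyloxy-5β,6α-dimethyl-1,5α,6β-tris(trimethylsilyloxy)-3,3a,4,5,6,7-hexahydro-2H-indene | C[Si](C)(C)OC=1CC[C@H]2[C@H](OCc3ccccc3)[C@@](C)(O[Si](C)(C)C)[C@](C)(O[Si](C)(C)C)CC=12 | intermediate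
19 | lithium ring-fusion enolate from 18 (not isolated) | [Li]OC=1CC[C@H]2[C@H](OCc3ccccc3)[C@@](C)(O[Si](C)(C)C)[C@](C)(O[Si](C)(C)C)CC=12 | intermediate
20 | 4β-benzyloxy-7aβ-hydroxy-5β,6α-dimethyl-5α,6β-bis(trimethylsilyloxy)-cis-octahydro-1H-inden-1-one | O=C1CC[C@H]2[C@H](OCc3ccccc3)[C@@](C)(O[Si](C)(C)C)[C@](C)(O[Si](C)(C)C)C[C@@]12O | intermediate
21 | dilithium 7a-alkoxide 1-en-1-olate of 20 (not isolated) | [Li]OC1=CC[C@H]2[C@H](OCc3ccccc3)[C@@](C)(O[Si](C)(C)C)[C@](C)(O[Si](C)(C)C)C[C@@]12O[Li] | intermediate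
22 | aldol adduct: 20 carrying at C2 (β) the 5-allyloxy-1-hydroxy-2,4-dimethyl-5-oxopentyl chain (C7 epimers) | O=C1[C@H](C(O)[C@H](C)C[C@H](C)C(=O)OCC=C)C[C@H]2[C@H](OCc3ccccc3)[C@@](C)(O[Si](C)(C)C)[C@](C)(O[Si](C)(C)C)C[C@@]12O | intermediate
23 | 7-O-triethylsilyl ether of 22 | O=C1[C@H](C(O[Si](CC)(CC)CC)[C@H](C)C[C@H](C)C(=O)OCC=C)C[C@H]2[C@H](OCc3ccccc3)[C@@](C)(O[Si](C)(C)C)[C@](C)(O[Si](C)(C)C)C[C@@]12O | intermediate
24 | carboxylic acid from 23 | O=C1[C@H](C(O[Si](CC)(CC)CC)[C@H](C)C[C@H](C)C(=O)O)C[C@H]2[C@H](OCc3ccccc3)[C@@](C)(O[Si](C)(C)C)[C@](C)(O[Si](C)(C)C)C[C@@]12O | intermediate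
25 | acyl Meldrum's acid from 24 | O=C1[C@H](C(O[Si](CC)(CC)CC)[C@H](C)C[C@H](C)C(=O)C3C(=O)OC(C)(C)OC3=O)C[C@H]2[C@H](OCc4ccccc4)[C@@](C)(O[Si](C)(C)C)[C@](C)(O[Si](C)(C)C)C[C@@]12O | intermediate
26 | acylketene from 25 (not isolated) | O=C1[C@H](C(O[Si](CC)(CC)CC)[C@H](C)C[C@H](C)C(=O)C=C=O)C[C@H]2[C@H](OCc3ccccc3)[C@@](C)(O[Si](C)(C)C)[C@](C)(O[Si](C)(C)C)C[C@@]12O | intermediate
27 | 11-membered β-keto lactone, O15–C1 ester (not isolated) | O=C1[C@H]2C[C@H]3[C@H](OCc4ccccc4)[C@@](C)(O[Si](C)(C)C)[C@](C)(O[Si](C)(C)C)C[C@@]13OC(=O)CC(=O)[C@@H](C)C[C@@H](C)C2O[Si](CC)(CC)CC | intermediate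
28 | alkylidene butenolide C2=C16 with 7-OTES and 12,13-bis-OTMS (not isolated) | C[C@@H]1C[C@H](C)C(=O)C2C(=O)O[C@]34C[C@@](C)(O[Si](C)(C)C)[C@](C)(O[Si](C)(C)C)[C@@H](OCc5ccccc5)[C@@H]4C[C@H](C=23)C1O[Si](CC)(CC)CC | intermediate
29 | alkylidene butenolide C2=C16 with free 7-, 12- and 13-OH (not isolated) | C[C@@H]1C[C@H](C)C(=O)C2C(=O)O[C@]34C[C@@](C)(O)[C@](C)(O)[C@@H](OCc5ccccc5)[C@@H]4C[C@H](C=23)C1O | intermediate
30 | 11-O-benzyl-7-deoxo-7-hydroxy derivative of the target (C7 epimers) | C[C@@H]1C[C@H](C)/C(O)=C2/C(=O)O[C@]34C[C@@](C)(O)[C@]5(C)O[C@]23[C@@H](C[C@H]4[C@@H]5OCc6ccccc6)C1O | intermediate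
31 | 11-O-benzyl ether of the target | C[C@@H]1C[C@H](C)/C(O)=C2/C(=O)O[C@]34C[C@@](C)(O)[C@]5(C)O[C@]23[C@@H](C[C@H]4[C@@H]5OCc6ccccc6)C1=O | intermediate
32 | CNP0073203.1 | C[C@@H]1C[C@H](C)/C(O)=C2/C(=O)O[C@]34C[C@@](C)(O)[C@]5(C)O[C@]23[C@@H](C[C@H]4[C@@H]5O)C1=O | target

**Totals and risks**

Total step count: 20. Longest linear sequence: 17 steps (6 → 32, steps 4–20); the aldehyde branch (1 → 5) adds 3 steps and joins at step 14.

Steps most likely to fail:

1. Step 18. The hindered tertiary ketol may capture the acylketene more slowly than the ketene oligomerises or is trapped by the ketone, so the 11-membered ring would not close and nothing downstream could follow. The fallback makes the ester bond intermolecularly and closes the eight-membered ring at C7–C8 instead; it sets out from 1 and 20 and comes back at 31. Anhydride 1 is opened with allyl alcohol and the pseudo-enantiomeric alkaloid to the (2S,4R) half-ester F1, which is condensed with Meldrum's acid (EDC, DMAP) to acyl Meldrum's acid F2. Heating F2 with ketol 20 in toluene gives β-keto ester F3 by intermolecular ketene capture, and Et3N closes the butenolide by Knoevenagel condensation to alkylidene butenolide allyl ester F4, whose C8–H2 is now vinylogously acidic. LiHMDS then effects a vinylogous Dieckmann cyclisation of the C8 dienolate onto the allyl ester, giving the cyclooctane C7 ketone F5, and TBAF removes the two TMS ethers so that 12-OH adds to C16 and gives 31.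

2. Step 5. The silyl enol ether diene may be protodesilylated by the strongly acidic catalyst, or the facial discrimination on the small enone may be poor. The fallback replaces catalyst control by substrate control; it sets out from 7 and comes back at 9. Diene 7 is added (EtAlCl2, CH2Cl2, −78 °C) to commercial (S)-4-(tert-butyldimethylsilyloxy)cyclopent-2-en-1-one, O=C1C=C[C@@H](O[Si](C)(C)C(C)(C)C)C1, anti to the silyloxy group, to give the 3-silyloxy hydrindanone F6. DBU eliminates the silanol to give the ring enone F7, and conjugate reduction with [(Ph3P)CuH]6 gives 9.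

3. Step 12. Enol silylation may go toward C8 (the methylene side) instead of the ring fusion, which would put the hydroxyl of step 13 on the wrong carbon. The fallback blocks C8 as an enone; it sets out from 17 and comes back at 20. Kinetic silylation of 17 (LDA, TMSCl, −78 °C) gives deliberately the C8-side silyl enol ether F8, and Saegusa–Ito oxidation (Pd(OAc)2, MeCN) gives the C8=C9 enone F9. The only remaining α-proton is at C7a, so LDA followed by the N-sulfonyloxaziridine gives the 7a-hydroxy enone F10, and [(Ph3P)CuH]6 reduces the enone to 20.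

**Further compounds**

F1 | step 18 | (2S,4R)-2,4-dimethyl-5-oxo-5-(prop-2-en-1-yloxy)pentanoic acid | OC(=O)[C@@H](C)C[C@@H](C)C(=O)OCC=C
F2 | step 18 | acyl Meldrum's acid of F1 | CC1(C)OC(=O)C(C(=O)[C@@H](C)C[C@@H](C)C(=O)OCC=C)C(=O)O1
F3 | step 18 | β-keto ester of ketol 20 (O15 acylated; allyl ester at C7) | O=C1CC[C@H]2[C@H](OCc3ccccc3)[C@@](C)(O[Si](C)(C)C)[C@](C)(O[Si](C)(C)C)C[C@@]12OC(=O)CC(=O)[C@@H](C)C[C@@H](C)C(=O)OCC=C
F4 | step 18 | alkylidene butenolide C2=C16 with open chain ending in the C7 allyl ester | C=CCOC(=O)[C@H](C)C[C@H](C)C(=O)C1C(=O)O[C@]23C[C@@](C)(O[Si](C)(C)C)[C@](C)(O[Si](C)(C)C)[C@@H](OCc4ccccc4)[C@@H]3CCC=12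
F5 | step 18 | cyclooctane-closed alkylidene butenolide with C7 ketone and 12,13-bis-OTMS | C[C@@H]1C[C@H](C)C(=O)C2C(=O)O[C@]34C[C@@](C)(O[Si](C)(C)C)[C@](C)(O[Si](C)(C)C)[C@@H](OCc5ccccc5)[C@@H]4C[C@H](C=23)C1=O
F6 | step 5 | 3-(tert-butyldimethylsilyloxy) derivative of 9 (silyloxy on the face of H-3a) | O=C1C[C@H](O[Si](C)(C)C(C)(C)C)[C@H]2CC(O[Si](C(C)C)(C(C)C)C(C)C)=C(C)C[C@@H]12
F7 | step 5 | 2,3-didehydro derivative of 9 (ring enone) | O=C1C=C[C@H]2CC(O[Si](C(C)C)(C(C)C)C(C)C)=C(C)C[C@@H]12
F8 | step 12 | C1=C2 (kinetic) tris-TMS enol ether isomer of 18 | C[Si](C)(C)OC1=CC[C@H]2[C@H](OCc3ccccc3)[C@@](C)(O[Si](C)(C)C)[C@](C)(O[Si](C)(C)C)C[C@@H]12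
F9 | step 12 | 2,3-didehydro enone with 5,6-bis-OTMS | O=C1C=C[C@H]2[C@H](OCc3ccccc3)[C@@](C)(O[Si](C)(C)C)[C@](C)(O[Si](C)(C)C)C[C@@H]12
F10 | step 12 | 7aβ-hydroxy derivative of F9 | O=C1C=C[C@H]2[C@H](OCc3ccccc3)[C@@](C)(O[Si](C)(C)C)[C@](C)(O[Si](C)(C)C)C[C@@]12O
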